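Amounts of partner and substrate are tied by one balance. Single product and other mono adduct each hold one partner and bis adduct holds two, so, side product aside and every amount counted as a percentage of the charged [substrate], bis adduct minus substrate plus free partner stays equal to the excess: the charged [partner] less the charged [substrate]. That excess is 56.0% in Saturday's, 20.0% in Monday's and 100% in Wednesday's.

all flasks: substrate 0.050 M
- south-west: partner 0.063 M; run made earlier
- north-east: partner 0.079 M; run made earlier
- south: partner 0.093 M; run made earlier
- Monday's: partner 0.0600 M; time 5.0 min
- Wednesday's: partner 0.100 M; time 5.0 min
- Saturday's: partner 0.0780 M; time 5.0 min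

| run | time / min | other mono adduct / % | substrate / % | single product / % | bis adduct / % |
|---|---|---|---|---|---|
| south-west | 0.417 | 20 | 67 | 10 | 4 |
| south-west | 1.00 | 34 | 43 | 12 | 9 |
| south-west | 2.00 | 44 | 31 | 14 | 16 |
| south-west | 5.00 | 46 | 13 | 7 | 26 |
| north-east | 0.667 | 33 | 49 | 12 | 7 |
| north-east | 2.00 | 45 | 15 | 12 | 20 |
| north-east | 3.00 | 45 | 14 | 10 | 28 |
| north-east | 5.00 | 49 | 7 | 6 | 37 |
| south | 0.667 | 38 | 42 | 10 | 9 |
| south | 2.00 | 46 | 14 | 9 | 28 |
| south | 3.00 | 45 | 7 | 9 | 36 |
| south | 5.00 | 43 | 5 | 2 | 46 |

(scatter of a reading: 1.5 percentage points)

1. which of these there is most of at the end, counted by the substrate in it, Monday's (bis adduct / single product / other mono adduct / substrate)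
2. which of these there is most of at the end, counted by the substrate in it, Wednesday's (bis adduct / single product / other mono adduct / substrate)
3. which of these there is most of at the end, counted by the substrate in it, Saturday's (bis adduct / single product / other mono adduct / substrate)
4. final amount of the leader among these, as a percentage of the substrate charged, in Monday's
5. final amount of the leader among these, as a percentage of the substrate charged, in Wednesday's
6. final amount of the leader among these, as a percentage of the substrate charged, in Saturday's

- a species is counted by the substrate in it: one side product counts as two
- amounts and yields of by-product count crystals too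
- given per volume of solution although it is solid: crystals
- on the list of suspects stand: substrate + partner -> other mono adduct + by-product; partner + single product -> bis adduct + by-product; substrate + single product -> side product; crystals <-> by-product; partner + other mono adduct -> bis adduct + by-product; substrate + partner -> single product + by-product

Two extreme flasks are solved in the head. With no second partner taken up, bis adduct is nil. With free substrate and free partner both gone, bis adduct equals the excess. The runs lie between: at 5.00 min the north-east run reads 37% of bis adduct against an excess of 58.0%. From the south-west run to the south run, the bis adduct read at that time rises by 0.333 of the rise in excess, a third.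

Carried from the south-west reading, that share gives bis adduct 24.0% in Monday's, 36.0% in Saturday's and 50.7% in Wednesday's. Monday's figure stands above its excess, which the balance allows while free substrate outweighs free partner. Other mono adduct reads 43% to 49% at that time, so this reckoning puts it ahead of bis adduct in Saturday's and Monday's, and puts bis adduct ahead in Wednesday's.

The forecast, reading other mono adduct as a “broad plateau”, names the same leaders: other mono adduct at 45.5% in Monday's, bis adduct at 50.5% in Wednesday's and other mono adduct at 47% in Saturday's.

The flasks give other mono adduct at 46.6% in Monday's, bis adduct at 51.0% in Wednesday's and other mono adduct at 47.2% in Saturday's. At 50.0 min Saturday's holds more bis adduct than other mono adduct, 57.3% against 38.0%, with substrate at 0.798%, and that bis adduct stands beside the excess of 56.0%.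

    substrate + partner → other mono adduct + by-product (k = 0.200 L mol⁻¹ s⁻¹)
    partner + single product → bis adduct + by-product (k = 0.260 L mol⁻¹ s⁻¹)
    substrate + single product → side product (k = 0.0240 L mol⁻¹ s⁻¹)
    crystals ⇌ by-product, rate k4*(cs4 - [by-product]) while solid is left; crystals form when [by-product] > cs4 (solubility = 5.70 mM, k = 1.10 s⁻¹)
    partner + other mono adduct → bis adduct + by-product (k = 0.0440 L mol⁻¹ s⁻¹)
    substrate + partner → single product + by-product (k = 0.100 L mol⁻¹ s⁻¹)

The neighbour of Monday's charged with 0.024 M of partner has less partner than substrate, which makes partner the limiting reagent. Its excess is −52.0%, so with bis adduct and free partner at nil the balance leaves 52.0% of substrate. That flask gives substrate 56% at 5.00 min, with bis adduct 4.19% and partner 3.2% of its charge.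

(The numbers in the tables were generated by integration on assumed constants.)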